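The γ-lactone ring is cut off the ten-membered carbocycle at the two ring-fusion atoms (germacrane numbering): C7 (bond to C11) and C8 (bond to the lactone oxygen). Their vicinal C–C/C–O pattern maps onto an alkene. The precursor is an acyclic, enantiopure (E)-alkenyl p-tolyl sulfoxide, S–C8H=C7H–, that already carries C1–C6 and C15. Dichloroketene lays its C–C(=O)–O unit across C7=C8 in one operation (O-acylation, [3,3] shift, thionium capture) and transfers chirality from sulfur to C7. The sulfide left on C8 then serves as the radical handle for trans-selective attachment of C9, C10 and C14. The CCl2 group becomes C11=C13, and ring-closing metathesis at the ring-cis C1=C10 bond closes the carbocycle.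

Key step: step 6

Remark on numbering: the ring is C1–C10 with C1=C10 and C4=C5. C7 and C8 are the lactone fusion atoms. C11, C12 and C13 are the lactone α-carbon, carbonyl carbon and exocyclic methylene. C14 is the acetoxymethyl carbon on C10 and C15 the acyloxymethyl carbon on C4. "Chain" means the (2Z)-3-{[(tert-butyldimethylsilyl)oxy]methyl}hepta-2,6-dien-1-yl group (C6, C5, C4 with C15, C3, C2, C1 and a terminal CH2).
Assumption: the sense of sulfur-to-carbon chirality transfer in step 6 is taken from the chair-like model stated there.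

Step 1
Reactants: 1 prop-2-yn-1-ol; 2 but-3-en-1-ylmagnesium bromide; 3 3-bromo-1-(trimethylsilyl)prop-1-yne
Product: 5 (2Z)-2-(but-3-en-1-yl)-6-(trimethylsilyl)hex-2-en-5-yn-1-ol, via cyclic alkenylmagnesium alkoxide 4 (not isolated)
Conditions: CuI (10 mol %), 2 (2.5 equiv), THF, 0 °C to rt; then 3 (2 equiv), 0 °C to rt; aq NH4Cl
Reagents that add atoms: none
Why: Copper-catalysed anti-carbomagnesiation of a propargylic alcohol puts the butenyl group on C4 and magnesium on C5 inside a five-membered chelate, so the following copper-catalysed SN2 propargylation places C6 cis to C15, which is the ring-trans C4=C5 geometry of the target.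

Step 2
Reactants: 5 (2Z)-2-(but-3-en-1-yl)-6-(trimethylsilyl)hex-2-en-5-yn-1-ol
Product: 6 tert-butyl{[(2Z)-2-(but-3-en-1-yl)-6-(trimethylsilyl)hex-2-en-5-yn-1-yl]oxy}dimethylsilane
Conditions: TBSCl, imidazole, CH2Cl2, rt
Reagents that add atoms: tert-butyldimethylsilyl chloride, CC(C)(C)[Si](C)(C)Cl
Why: Standard silylation of the primary allylic alcohol masks the C15 oxygen for the organometallic, ketene, enolate and radical steps ahead and creates no stereocentre.

Step 3
Reactants: 6 tert-butyl{[(2Z)-2-(but-3-en-1-yl)-6-(trimethylsilyl)hex-2-en-5-yn-1-yl]oxy}dimethylsilane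
Product: 7 tert-butyl{[(2Z)-2-(but-3-en-1-yl)hex-2-en-5-yn-1-yl]oxy}dimethylsilane
Conditions: K2CO3 (cat.), MeOH, rt
Reagents that add atoms: none
Why: Carbonate-catalysed protodesilylation cleaves only the alkynyl C–Si bond and should leave the silyl ether and the skipped enyne untouched.

Step 4
Reactants: 7 tert-butyl{[(2Z)-2-(but-3-en-1-yl)hex-2-en-5-yn-1-yl]oxy}dimethylsilane
Product: 9 tert-butyl{[(2Z,5E)-2-(but-3-en-1-yl)-6-iodohexa-2,5-dien-1-yl]oxy}dimethylsilane, via (E)-alkenylzirconocene chloride 8 (not isolated)
Conditions: Cp2ZrHCl (1.1 equiv), THF, rt; then I2, 0 °C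
Reagents that add atoms: iodine, II
Why: In this hydrozirconation–iodination, Cp2ZrHCl adds syn and terminally to the alkyne much faster than to the monosubstituted alkene, and iodinolysis with retention should give the (E)-iodide at C7=C8.

Step 5
Reactants: 9 tert-butyl{[(2Z,5E)-2-(but-3-en-1-yl)-6-iodohexa-2,5-dien-1-yl]oxy}dimethylsilane; 10 (1S,2R,5S)-menthyl (R)-4-methylbenzenesulfinate
Product: 13 tert-butyl({(2Z,5E)-2-(but-3-en-1-yl)-6-[(S)-4-methylbenzenesulfinyl]hexa-2,5-dien-1-yl}oxy)dimethylsilane, via (E)-alkenyllithium 11 (not isolated), via (E)-alkenylmagnesium bromide 12 (not isolated)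
Conditions: t-BuLi (2 equiv), Et2O, −78 °C; MgBr2·OEt2; then 10, THF, −78 to −20 °C
Reagents that add atoms: none
Why: In this Andersen sulfoxide synthesis, iodine–lithium exchange and transmetalation keep the (E)-geometry and the alkenyl Grignard reagent displaces menthoxide from sulfur with inversion, so the (R)-sulfinate should give the (S)-sulfoxide.

Step 6
Reactants: 13 tert-butyl({(2Z,5E)-2-(but-3-en-1-yl)-6-[(S)-4-methylbenzenesulfinyl]hexa-2,5-dien-1-yl}oxy)dimethylsilane; 14 trichloroacetyl chloride
Product: 18 (4S,5S)-3,3-dichloro-4-[chain]-5-[(4-methylphenyl)sulfanyl]oxolan-2-one (C6 chain trans to S-tolyl), via dichloroketene 15 (not isolated), via acyloxysulfonium enolate 16 (not isolated), via thionium carboxylate 17 (not isolated)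
Conditions: 14 (2 equiv, slow addition), Zn(Cu) (5 equiv), THF, −45 to 0 °C
Reagents that add atoms: none
Why: Dichloroketene 15, released from 14 by zinc, is attacked by the nucleophilic sulfinyl oxygen of 13 to give the acyloxysulfonium enolate 16, whose charge-accelerated [3,3]-sigmatropic shift joins the enolate carbon C11 to C7 while the S–O bond breaks, and the carboxylate of 17 then closes onto the thionium carbon C8 (vinyl sulfoxide–dichloroketene lactonisation, an additive Pummerer process also called the Marino annulation). The only ring closed is the γ-lactone, by 5-exo-trig attack of carboxylate oxygen on the C8=S+ bond. C7 is controlled by the sulfur stereocentre: in the chair-like array the S–O bond stands perpendicular to the alkene plane, the sulfur lone pair lies inside over the C=C bond and the tolyl group points outside, so the (S)-sulfoxide on the (E)-alkene should deliver C11 to the face that gives the C7 configuration of the target (descriptor 4S here only because chlorine raises the rank of C11). C8 follows from suprafacial collapse of the ion pair, which should put S-tolyl trans to the C6 chain, and this centre is deliberately reset in step 11. The step needs chemoselectivity for S=O over the C1 vinyl group and the C4=C5 bond, which the far higher nucleophilicity of the sulfinyl oxygen, the low temperature and the slow release of the ketene should secure, and the base-free zinc conditions spare the doubly allylic C6 hydrogens from vinylogous Pummerer loss.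

Step 7
Reactants: 18 (4S,5S)-3,3-dichloro-4-[chain]-5-[(4-methylphenyl)sulfanyl]oxolan-2-one
Product: 19 (4R,5S)-4-[chain]-5-[(4-methylphenyl)sulfanyl]oxolan-2-one
Conditions: Al(Hg), THF–H2O (9:1), 0 °C to rt
Reagents that add atoms: none
Why: Reductive dechlorination by electron transfer removes both α-chlorines through the enolate, while the O,S-acetal, the silyl ether and the isolated alkenes are not reducible under these neutral conditions and C7 is untouched.

Step 8
Reactants: 19 (4R,5S)-4-[chain]-5-[(4-methylphenyl)sulfanyl]oxolan-2-one; 20 N,N-dimethylmethyleneiminium iodide (Eschenmoser's salt)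
Product: 22 (3S,4R,5S)-3-[(dimethylamino)methyl]-4-[chain]-5-[(4-methylphenyl)sulfanyl]oxolan-2-one, via lithium enolate 21 (not isolated)
Conditions: LiN(i-Pr)2 (1.1 equiv), THF, −78 °C; then 20, −78 to 0 °C
Reagents that add atoms: none
Why: Mannich alkylation of the lactone enolate brings in C13 anti to the C7 chain and stores the later exocyclic methylene as an amine that is inert to radicals.

Step 9
Reactants: 23 2-methylprop-2-en-1-ol
Product: 25 2-[(tributylstannyl)methyl]prop-2-en-1-ol, via O,C-dilithio dianion 24 (not isolated)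
Conditions: n-BuLi (2.2 equiv), TMEDA, Et2O, 0 °C to rt; then Bu3SnCl, −78 °C to rt; aq work-up
Reagents that add atoms: tributyltin chloride, CCCC[Sn](Cl)(CCCC)CCCC
Why: Alkoxide-directed allylic lithiation to the O,C-dianion followed by C-stannylation is the standard entry to 2-(hydroxymethyl)allyl metals, and any O–Sn bond is hydrolysed on work-up.

Step 10
Reactants: 25 2-[(tributylstannyl)methyl]prop-2-en-1-ol
Product: 26 2-[(tributylstannyl)methyl]prop-2-en-1-yl acetate
Conditions: Ac2O, pyridine, DMAP (cat.), CH2Cl2, 0 °C to rt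
Reagents that add atoms: acetic anhydride, CC(=O)OC(C)=O
Why: Routine acetylation installs the acetate that ends as the C14 ester of the target.

Step 11
Reactants: 22 (3S,4R,5S)-3-[(dimethylamino)methyl]-4-[chain]-5-[(4-methylphenyl)sulfanyl]oxolan-2-one; 26 2-[(tributylstannyl)methyl]prop-2-en-1-yl acetate
Product: 27 (3S,4R,5S)-5-[2-(acetoxymethyl)prop-2-en-1-yl]-3-[(dimethylamino)methyl]-4-[chain]oxolan-2-one
Conditions: 26 (3 equiv), AIBN (portions), benzene, 80 °C
Reagents that add atoms: none
Why: In this Keck radical allylation the stannyl radical cleaves the weak acetal-type C8–S bond and the α-acyloxy radical adds to 26 from the face opposite the C7 chain before β-scission of tin, which should set 8S (trans to C7) with the C8–O bond intact and bring in C9, C10 and C14 with the acetate in place.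

Step 12
Reactants: 27 (3S,4R,5S)-5-[2-(acetoxymethyl)prop-2-en-1-yl]-3-[(dimethylamino)methyl]-4-[chain]oxolan-2-one
Product: 29 (4R,5S)-5-[2-(acetoxymethyl)prop-2-en-1-yl]-3-methylidene-4-[chain]oxolan-2-one, via trimethylammonium iodide 28 (not isolated)
Conditions: MeI, THF, rt; then aq NaHCO3, EtOAc, rt
Reagents that add atoms: none
Why: Quaternisation and E1cB (Hofmann-type) loss of trimethylamine complete the Eschenmoser methylenation under conditions too mild for the acetate or silyl ether and erase the auxiliary C11 stereocentre as planned.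

Step 13
Reactants: 29 (4R,5S)-5-[2-(acetoxymethyl)prop-2-en-1-yl]-3-methylidene-4-[chain]oxolan-2-one
Product: 30 (7R,8S)-14-acetoxy-15-(tert-butyldimethylsilyloxy)germacra-1(10),4,11(13)-trien-12,8-olide (C1=C10 ring-cis; C4=C5 ring-trans)
Conditions: second-generation Hoveyda–Grubbs catalyst (15 mol %, portions), 1,4-benzoquinone (30 mol %), toluene, 1 mM, 80 °C, argon sparge
Reagents that add atoms: none
Why: Ring-closing metathesis should start at the monosubstituted C1 alkene and close onto the 1,1-disubstituted C10 alkene, the electron-poor α-methylene lactone being a poor partner, and the ten-membered ring should favour the ring-cis geometry for the new trisubstituted bond next to the ring-trans C4=C5 bond.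

Step 14
Reactants: 30 (7R,8S)-14-acetoxy-15-(tert-butyldimethylsilyloxy)germacra-1(10),4,11(13)-trien-12,8-olide
Product: 31 (7R,8S)-14-acetoxy-15-bromogermacra-1(10),4,11(13)-trien-12,8-olide
Conditions: Ph3PBr2 (1.2 equiv), CH2Cl2, 0 °C to rt
Reagents that add atoms: dibromotriphenylphosphorane, BrP(Br)(c1ccccc1)(c1ccccc1)c1ccccc1
Why: Appel-type direct bromination of the silyl ether runs through the alkoxyphosphonium ion and SN2 attack of bromide at the primary allylic C15 under essentially neutral conditions, so the acid-sensitive cyclodecadiene sees neither fluoride nor protic acid.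

Step 15
Reactants: 32 ethyl 2-(hydroxymethyl)prop-2-enoate
Product: 33 caesium 2-(hydroxymethyl)prop-2-enoate
Conditions: CsOH·H2O (1.0 equiv), THF–H2O, 0 °C; evaporation and drying in vacuo
Reagents that add atoms: caesium hydroxide, [Cs+].[OH-]
Why: Saponification with one equivalent of CsOH gives the dry caesium carboxylate directly and avoids isolation of the polymerisable free acid.

Step 16
Reactants: 31 (7R,8S)-14-acetoxy-15-bromogermacra-1(10),4,11(13)-trien-12,8-olide; 33 caesium 2-(hydroxymethyl)prop-2-enoate
Product: 34 CNP0126545.1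
Conditions: 33 (1.5 equiv), DMF, 0 °C to rt
Reagents that add atoms: none
Why: Caesium carboxylate alkylation (SN2) at the primary allylic bromide should be far faster than any reaction of the neutral hydroxyl group or attack at the hindered C5 terminus, so the hydroxy acrylate is attached without a protecting group and no stereocentre is touched.

Compound list
1 | prop-2-yn-1-ol (propargyl alcohol) | C#CCO | starting material
2 | but-3-en-1-ylmagnesium bromide | C=CCC[Mg]Br | starting material
3 | 3-bromo-1-(trimethylsilyl)prop-1-yne | C[Si](C)(C)C#CCBr | starting material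
4 | cyclic alkenylmagnesium alkoxide, 4-(but-3-en-1-yl)-2,5-dihydro-1,2-oxamagnesole (Mg on C5, cis to C15) | C=CCCC1=C[Mg]OC1 | intermediate
5 | (2Z)-2-(but-3-en-1-yl)-6-(trimethylsilyl)hex-2-en-5-yn-1-ol | OC/C(CCC=C)=C\CC#C[Si](C)(C)C | intermediate
6 | tert-butyl{[(2Z)-2-(but-3-en-1-yl)-6-(trimethylsilyl)hex-2-en-5-yn-1-yl]oxy}dimethylsilane | CC(C)(C)[Si](C)(C)OC/C(CCC=C)=C\CC#C[Si](C)(C)C | intermediate
7 | tert-butyl{[(2Z)-2-(but-3-en-1-yl)hex-2-en-5-yn-1-yl]oxy}dimethylsilane | CC(C)(C)[Si](C)(C)OC/C(CCC=C)=C\CC#C | intermediate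
8 | (E)-alkenylzirconocene chloride from 7 (cyclopentadienyl rings drawn σ-bonded) | CC(C)(C)[Si](C)(C)OC/C(CCC=C)=C\C/C=C/[Zr](Cl)(C1C=CC=C1)C1C=CC=C1 | intermediate
9 | tert-butyl{[(2Z,5E)-2-(but-3-en-1-yl)-6-iodohexa-2,5-dien-1-yl]oxy}dimethylsilane | CC(C)(C)[Si](C)(C)OC/C(CCC=C)=C\C/C=C/I | intermediate
10 | (1S,2R,5S)-menthyl (R)-4-methylbenzenesulfinate | C[C@H]1CC[C@@H]([C@H](C1)O[S@@](=O)c2ccc(C)cc2)C(C)C | starting material
11 | (E)-alkenyllithium from 9 | CC(C)(C)[Si](C)(C)OC/C(CCC=C)=C\C/C=C/[Li] | intermediate
12 | (E)-alkenylmagnesium bromide from 11 | CC(C)(C)[Si](C)(C)OC/C(CCC=C)=C\C/C=C/[Mg]Br | intermediate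
13 | tert-butyl({(2Z,5E)-2-(but-3-en-1-yl)-6-[(S)-4-methylbenzenesulfinyl]hexa-2,5-dien-1-yl}oxy)dimethylsilane | CC(C)(C)[Si](C)(C)OC/C(CCC=C)=C\C/C=C/[S@](=O)c1ccc(C)cc1 | intermediate
14 | trichloroacetyl chloride | ClC(Cl)(Cl)C(Cl)=O | starting material
15 | dichloroketene | ClC(Cl)=C=O | intermediate
16 | acyloxysulfonium enolate (zwitterion from 13 and 15) | CC(C)(C)[Si](C)(C)OC/C(CCC=C)=C\C/C=C/[S@+](OC([O-])=C(Cl)Cl)c1ccc(C)cc1 | intermediate
17 | thionium carboxylate (zwitterion after the [3,3] shift, C7–C11 bond made) | CC(C)(C)[Si](C)(C)OC/C(CCC=C)=C\C[C@@H](C=[S+]c1ccc(C)cc1)C(Cl)(Cl)C(=O)[O-] | intermediate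
18 | (4S,5S)-3,3-dichloro-4-[chain]-5-[(4-methylphenyl)sulfanyl]oxolan-2-one, chain and S-tolyl trans | CC(C)(C)[Si](C)(C)OC/C(CCC=C)=C\C[C@@H]1C(Cl)(Cl)C(=O)O[C@H]1Sc2ccc(C)cc2 | intermediate
19 | (4R,5S)-4-[chain]-5-[(4-methylphenyl)sulfanyl]oxolan-2-one | CC(C)(C)[Si](C)(C)OC/C(CCC=C)=C\C[C@@H]1CC(=O)O[C@H]1Sc2ccc(C)cc2 | intermediate
20 | N,N-dimethylmethyleneiminium iodide (Eschenmoser's salt) | C[N+](C)=C.[I-] | starting material
21 | lithium enolate of 19 | CC(C)(C)[Si](C)(C)OC/C(CCC=C)=C\C[C@@H]1C=C([O-])O[C@H]1Sc2ccc(C)cc2.[Li+] | intermediate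
22 | (3S,4R,5S)-3-[(dimethylamino)methyl]-4-[chain]-5-[(4-methylphenyl)sulfanyl]oxolan-2-one | CC(C)(C)[Si](C)(C)OC/C(CCC=C)=C\C[C@@H]1[C@@H](CN(C)C)C(=O)O[C@H]1Sc2ccc(C)cc2 | intermediate
23 | 2-methylprop-2-en-1-ol (methallyl alcohol) | CC(=C)CO | starting material
24 | O,C-dilithio dianion of 23 | [Li]CC(=C)CO[Li] | intermediate
25 | 2-[(tributylstannyl)methyl]prop-2-en-1-ol | OCC(=C)C[Sn](CCCC)(CCCC)CCCC | intermediate
26 | 2-[(tributylstannyl)methyl]prop-2-en-1-yl acetate | CC(=O)OCC(=C)C[Sn](CCCC)(CCCC)CCCC | intermediate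
27 | (3S,4R,5S)-5-[2-(acetoxymethyl)prop-2-en-1-yl]-3-[(dimethylamino)methyl]-4-[chain]oxolan-2-one | CC(C)(C)[Si](C)(C)OC/C(CCC=C)=C\C[C@@H]1[C@@H](CN(C)C)C(=O)O[C@H]1CC(=C)COC(C)=O | intermediate
28 | trimethylammonium iodide of 27 | CC(C)(C)[Si](C)(C)OC/C(CCC=C)=C\C[C@@H]1[C@@H](C[N+](C)(C)C)C(=O)O[C@H]1CC(=C)COC(C)=O.[I-] | intermediate
29 | (4R,5S)-5-[2-(acetoxymethyl)prop-2-en-1-yl]-3-methylidene-4-[chain]oxolan-2-one | CC(C)(C)[Si](C)(C)OC/C(CCC=C)=C\C[C@@H]1C(=C)C(=O)O[C@H]1CC(=C)COC(C)=O | intermediate
30 | (7R,8S)-14-acetoxy-15-(tert-butyldimethylsilyloxy)germacra-1(10),4,11(13)-trien-12,8-olide, C1=C10 ring-cis (CIP E), C4=C5 ring-trans (CIP Z), trans-fused lactone | CC(C)(C)[Si](C)(C)OC/C1=C\C[C@@H]2C(=C)C(=O)O[C@H]2C/C(COC(C)=O)=C\CC1 | intermediate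
31 | (7R,8S)-14-acetoxy-15-bromogermacra-1(10),4,11(13)-trien-12,8-olide, same alkene geometries | BrC/C1=C\C[C@@H]2C(=C)C(=O)O[C@H]2C/C(COC(C)=O)=C\CC1 | intermediate
32 | ethyl 2-(hydroxymethyl)prop-2-enoate | C=C(CO)C(=O)OCC | starting material
33 | caesium 2-(hydroxymethyl)prop-2-enoate | C=C(CO)C(=O)[O-].[Cs+] | intermediate
34 | CNP0126545.1, (7R,8S)-14-acetoxy-15-[2-(hydroxymethyl)acryloyloxy]germacra-1(10),4,11(13)-trien-12,8-olide | C=C(CO)C(=O)OC/C1=C\C[C@@H]2C(=C)C(=O)O[C@H]2C/C(COC(C)=O)=C\CC1 | target

Total step count: 16. Longest linear sequence: 13 steps (steps 1–8, 11–14 and 16).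

Steps most likely to fail

Step 6. The ketene may add [2+2] to the C1 vinyl group. The sulfoxide may simply be deoxygenated. The acyloxysulfonium ion may lose a doubly allylic C6 hydrogen. Reaction through the conformer with the tolyl group inside would erode facial selectivity. The fallback sets out from 13 and replaces the ketene by a neutral ketene silyl acetal. 1-(tert-Butyldimethylsilyloxy)-1-methoxyethene with catalytic ZnI2 in MeCN silylates the sulfinyl oxygen, adds the acetate carbon to C7 and moves the siloxy group to C8 (additive Pummerer reaction). This should give methyl (3R)-4-(tert-butyldimethylsilyloxy)-4-[(4-methylphenyl)sulfanyl]-3-[chain]butanoate F1, epimeric at C8. Catalytic TMSOTf in CH2Cl2 then ionises the siloxy group, and the ester carbonyl oxygen closes onto the thionium ion with loss of its methyl group. The route is rejoined at 19, which makes step 7 unnecessary.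

Step 13. Cross-metathesis of the C1 vinyl groups may outrun closure of the strained ring and lead to oligomers. Ruthenium hydrides may shift the alkenes, or the ring may close with the wrong geometry. The fallback sets out from 29 and takes the ring-trans alkene out of the closing event. mCPBA (1 equiv, NaHCO3, CH2Cl2, 0 °C) should epoxidise the most electron-rich bond, C4=C5, to the 4,5-epoxide of 29 F2; either face is acceptable because both converge. Ring-closing metathesis is then run on this more flexible substrate to give the parthenolide-type macrocyclic 4,5-epoxide F3. Stereospecific deoxygenation with Ph3P=Se and CF3CO2H in CH2Cl2 (episelenide extrusion with retention of geometry) restores C4=C5. The route is rejoined at 30.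

Step 11. Homolysis of the C8–S bond may be too slow to carry the chain. The radical may abstract allylic hydrogen instead of adding, or the facial selectivity at C8 may be poor. The fallback sets out from 22 and is polar instead of radical. The amine is masked as its triflate salt (TfOH, 1 equiv). The sulfur is activated with dimethyl(methylthio)sulfonium triflate, as in C-glycosylation of thioglycosides, so that only the C–S bond can ionise. The acyloxocarbenium ion is trapped anti to the C7 chain by commercial 2-[(trimethylsilyl)methyl]prop-2-en-1-yl acetate (Hosomi–Sakurai allylation, CH2Cl2, −40 °C). Basic work-up should give 27 directly, so the route is rejoined at 27 without any new compound.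

Further compounds
F1 | step 6 | methyl (3R)-4-(tert-butyldimethylsilyloxy)-4-[(4-methylphenyl)sulfanyl]-3-[chain]butanoate (epimers at C8) | CC(C)(C)[Si](C)(C)OC/C(CCC=C)=C\C[C@@H](C(O[Si](C)(C)C(C)(C)C)Sc1ccc(C)cc1)CC(=O)OC
F2 | step 13 | 4,5-epoxide of 29 (C15 and C6 cis on the oxirane; one of the two convergent face isomers drawn) | CC(C)(C)[Si](C)(C)OC[C@@]1(CCC=C)O[C@H]1C[C@@H]2C(=C)C(=O)O[C@H]2CC(=C)COC(C)=O
F3 | step 13 | macrocyclic 4,5-epoxide, (7R,8S)-14-acetoxy-15-(tert-butyldimethylsilyloxy)-4,5-epoxygermacra-1(10),11(13)-dien-12,8-olide | CC(C)(C)[Si](C)(C)OC[C@]13O[C@H]3C[C@@H]2C(=C)C(=O)O[C@H]2C/C(COC(C)=O)=C\CC1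
F0 | step 11 | none | none
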